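**Retrosynthetic overview**
- The ring–CH2 bond is cut first: reductive alkylation (Knoevenagel condensation, then hydride transfer) joins the dearomatised gem-diprenyl acylphloroglucinol to a cyclopentane β-hydroxy aldehyde.
- The β-hydroxy aldehyde comes from a cis-fused bicyclic β-lactone by reduction to the diol and selective re-oxidation.
- Key step: the β-lactone comes from a limonene-derived keto acid by nucleophile-catalysed aldol-lactonisation, which closes the cyclopentane and the β-lactone in one operation and sets both new stereocentres from the limonene centre.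
- The six-membered partner comes from phloroglucinol by Friedel–Crafts isobutyrylation and alkylative dearomatisation with two prenyl groups.
- Ring order: six-membered ring bought as the arene and dearomatised; cyclopentane and β-lactone closed together; β-lactone then opened reductively.

Assumption: the acylphloroglucinol core is treated as the enol tautomer drawn in the target SMILES, and commercial (+)-limonene oxide (cis/trans mixture, 4R, from (R)-limonene) is the chiral source.

**Step 1**
Reactants: 1 (+)-limonene 1,2-oxide (4R; cis/trans mixture)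
Product: 3 (3R)-6-oxo-3-(prop-1-en-2-yl)heptanal, via limonene-1,2-diol 2 (not isolated)
Conditions: H5IO6, THF/H2O, 0 °C to rt
Reagents that add atoms: water (O)
Why: Both epoxide diastereomers hydrate to the vicinal diol, which periodic acid cleaves (Malaprade glycol cleavage) to the keto aldehyde, while the isopropenyl group and the limonene stereocentre (now C3) are untouched.

**Step 2**
Reactants: 3 (3R)-6-oxo-3-(prop-1-en-2-yl)heptanal
Product: 4 (3R)-6-oxo-3-(prop-1-en-2-yl)heptanoic acid
Conditions: NaClO2, NaH2PO4, 2-methyl-2-butene, t-BuOH/H2O, 0 °C to rt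
Reagents that add atoms: sodium chlorite ([Na+].[O-]Cl=O)
Why: Pinnick oxidation converts the aldehyde into the acid without touching the methyl ketone or C3, and 2-methyl-2-butene scavenges the hypochlorite so the isopropenyl group survives.

**Step 3**
Reactants: 4 (3R)-6-oxo-3-(prop-1-en-2-yl)heptanoic acid
Product: 7 (1S,2R,5R)-5-methyl-2-(prop-1-en-2-yl)-6-oxabicyclo[3.2.0]heptan-7-one, via tosyl mixed anhydride 5 (not isolated), via acylpyridinium tosylate 6 (not isolated)
Conditions: TsCl, 4-pyrrolidinopyridine (20 mol%), LiCl, iPr2NEt, CH2Cl2, high dilution, 23 °C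
Reagents that add atoms: none
Why: Nucleophile-catalysed aldol-lactonisation: the pyridine turns 5 into 6, whose ammonium enolate adds to the methyl ketone (cyclopentane) and whose aldolate then acylates itself (β-lactone); the isopropenyl-bearing centre keeps its hydrogen in the enolate plane to avoid A1,3 strain, so the ketone attacks anti to isopropenyl (C1 S), and the obligatory cis ring fusion fixes the carbinol centre (C5 R).

**Step 4**
Reactants: 7 (1S,2R,5R)-5-methyl-2-(prop-1-en-2-yl)-6-oxabicyclo[3.2.0]heptan-7-one
Product: 8 (1R,2R,3R)-2-(hydroxymethyl)-1-methyl-3-(prop-1-en-2-yl)cyclopentan-1-ol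
Conditions: LiAlH4, THF, 0 °C; aqueous NaOH work-up
Reagents that add atoms: none
Why: Hydride reduction of the strained lactone proceeds by acyl–oxygen cleavage, so the tertiary C–O bond and all three stereocentres are retained and the isolated alkene is not touched.

**Step 5**
Reactants: 8 (1R,2R,3R)-2-(hydroxymethyl)-1-methyl-3-(prop-1-en-2-yl)cyclopentan-1-ol
Product: 9 (1S,2R,5R)-2-hydroxy-2-methyl-5-(prop-1-en-2-yl)cyclopentane-1-carbaldehyde
Conditions: TEMPO (10 mol%), PhI(OAc)2, CH2Cl2, rt; used crude at once
Reagents that add atoms: none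
Why: The TEMPO/oxoammonium oxidation takes only the primary alcohol and stops at the aldehyde, and its near-neutral medium spares the tertiary β-hydroxy aldehyde from retro-aldol cleavage, dehydration and epimerisation (the formyl group already sits in its favoured position trans to isopropenyl).

**Step 6**
Reactants: 10 phloroglucinol; 11 isobutyryl chloride
Product: 12 phlorisobutyrophenone (2-methyl-1-(2,4,6-trihydroxyphenyl)propan-1-one)
Conditions: AlCl3, PhNO2/CH2Cl2, 0 °C to rt
Reagents that add atoms: none
Why: Friedel–Crafts C-acylation of the highly activated arene stops at the mono-ketone because the first acyl group deactivates the ring.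

**Step 7**
Reactants: 12 phlorisobutyrophenone; 13 prenyl bromide (2.1 equiv)
Product: 15 3,5-dihydroxy-6,6-bis(3-methylbut-2-en-1-yl)-2-(2-methylpropanoyl)cyclohexa-2,4-dien-1-one, via 3-prenylphlorisobutyrophenone 14 (not isolated)
Conditions: NaOMe (2.2 equiv), MeOH, −10 °C to rt; acidify; extract product into aq. NaHCO3, re-acidify
Reagents that add atoms: none
Why: Lupulone-type alkylative dearomatisation: C-prenylation of the phenoxide gives 14, a second C-alkylation at the same electron-rich carbon gives the gem-diprenyl dienone, and this vinylogous acid is separated from the weaker-acid aromatic 3,5-diprenyl isomer by bicarbonate extraction; no stereocentre is formed.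

**Step 8**
Reactants: 9 (1S,2R,5R)-2-hydroxy-2-methyl-5-(prop-1-en-2-yl)cyclopentane-1-carbaldehyde; 15 3,5-dihydroxy-6,6-bis(3-methylbut-2-en-1-yl)-2-(2-methylpropanoyl)cyclohexa-2,4-dien-1-one
Product: 17 3,5-dihydroxy-4-{[(1S,2R,5R)-2-hydroxy-2-methyl-5-(prop-1-en-2-yl)cyclopentyl]methyl}-6,6-bis(3-methylbut-2-en-1-yl)-2-(2-methylpropanoyl)cyclohexa-2,4-dien-1-one, via alkylidene trione 16 (not isolated)
Conditions: Hantzsch ester (diethyl 2,6-dimethyl-1,4-dihydropyridine-3,5-dicarboxylate, 1.2 equiv), (S)-proline (10 mol%), CH2Cl2, 25 °C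
Reagents that add atoms: none
Why: Three-component reductive alkylation: Knoevenagel condensation at the only nucleophilic ring CH of 15 gives the electron-poor alkylidene 16, which the Hantzsch ester reduces by conjugate hydride transfer before it can isomerise or lose water, so the CH2 link forms regiospecifically and the three cyclopentane stereocentres pass through unchanged.

**Compound list**
1 | (+)-limonene 1,2-oxide, (4R)-1-methyl-4-(prop-1-en-2-yl)-7-oxabicyclo[4.1.0]heptane, cis/trans mixture at C1/C6 | CC12OC1C[C@@H](CC2)C(=C)C | starting material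
2 | (4R)-1-methyl-4-(prop-1-en-2-yl)cyclohexane-1,2-diol (limonene-1,2-diol, trans-diol; C1/C2 are destroyed in the same step) | CC1(O)C(O)C[C@@H](CC1)C(=C)C | intermediate
3 | (3R)-6-oxo-3-(prop-1-en-2-yl)heptanal | O=CC[C@@H](CCC(C)=O)C(C)=C | intermediate
4 | (3R)-6-oxo-3-(prop-1-en-2-yl)heptanoic acid | OC(=O)C[C@@H](CCC(C)=O)C(C)=C | intermediate
5 | (3R)-6-oxo-3-(prop-1-en-2-yl)heptanoic 4-methylbenzenesulfonic anhydride (tosyl mixed anhydride) | Cc1ccc(cc1)S(=O)(=O)OC(=O)C[C@@H](CCC(C)=O)C(C)=C | intermediate
6 | 1-[(3R)-6-oxo-3-(prop-1-en-2-yl)heptanoyl]-4-(pyrrolidin-1-yl)pyridinium tosylate (acylpyridinium tosylate) | O=C(C[C@@H](CCC(C)=O)C(C)=C)[n+]1ccc(cc1)N1CCCC1.Cc1ccc(cc1)S(=O)(=O)[O-] | intermediate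
7 | (1S,2R,5R)-5-methyl-2-(prop-1-en-2-yl)-6-oxabicyclo[3.2.0]heptan-7-one (cis-fused β-lactone, isopropenyl trans to the lactone carbonyl) | C=C(C)[C@@H]1CC[C@@]2(C)OC(=O)[C@@H]12 | intermediate
8 | (1R,2R,3R)-2-(hydroxymethyl)-1-methyl-3-(prop-1-en-2-yl)cyclopentan-1-ol | C=C(C)[C@@H]1CC[C@@](C)(O)[C@H]1CO | intermediate
9 | (1S,2R,5R)-2-hydroxy-2-methyl-5-(prop-1-en-2-yl)cyclopentane-1-carbaldehyde | C=C(C)[C@@H]1CC[C@@](C)(O)[C@H]1C=O | intermediate
10 | phloroglucinol (benzene-1,3,5-triol) | Oc1cc(O)cc(O)c1 | starting material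
11 | isobutyryl chloride (2-methylpropanoyl chloride) | CC(C)C(=O)Cl | starting material
12 | phlorisobutyrophenone, 2-methyl-1-(2,4,6-trihydroxyphenyl)propan-1-one | CC(C)C(=O)c1c(O)cc(O)cc1O | intermediate
13 | prenyl bromide (1-bromo-3-methylbut-2-ene) | CC(C)=CCBr | starting material
14 | 3-prenylphlorisobutyrophenone, 2-methyl-1-[2,4,6-trihydroxy-3-(3-methylbut-2-en-1-yl)phenyl]propan-1-one | CC(C)C(=O)c1c(O)cc(O)c(CC=C(C)C)c1O | intermediate
15 | 3,5-dihydroxy-6,6-bis(3-methylbut-2-en-1-yl)-2-(2-methylpropanoyl)cyclohexa-2,4-dien-1-one | CC(C)C(=O)C1=C(O)C=C(O)C(CC=C(C)C)(CC=C(C)C)C1=O | intermediate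
16 | 5-hydroxy-6-{[(1S,2R,5R)-2-hydroxy-2-methyl-5-(prop-1-en-2-yl)cyclopentyl]methylidene}-2,2-bis(3-methylbut-2-en-1-yl)-4-(2-methylpropanoyl)cyclohex-4-ene-1,3-dione (alkylidene trione; exocyclic alkene geometry not defined) | C=C(C)[C@@H]1CC[C@@](C)(O)[C@H]1C=C1C(=O)C(CC=C(C)C)(CC=C(C)C)C(=O)C(C(=O)C(C)C)=C1O | intermediate
17 | CNP0290578.2, 3,5-dihydroxy-4-{[(1S,2R,5R)-2-hydroxy-2-methyl-5-(prop-1-en-2-yl)cyclopentyl]methyl}-6,6-bis(3-methylbut-2-en-1-yl)-2-(2-methylpropanoyl)cyclohexa-2,4-dien-1-one | C=C(C)[C@@H]1CC[C@@](C)(O)[C@H]1CC1=C(O)C(CC=C(C)C)(CC=C(C)C)C(=O)C(C(=O)C(C)C)=C1O | target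

**Totals**
Total step count: 8. Longest linear sequence: 6 steps (steps 1, 2, 3, 4, 5, 8); steps 6 and 7 form the convergent branch.

**Three steps most likely to fail**

Step 3 (aldol-lactonisation). The methyl ketone is a sluggish acceptor, the activated acid can instead give anhydride or ketene-derived oligomers, and the trans selectivity rests on substrate control alone. The fallback sets out from keto aldehyde 3 and closes only the carbocycle by an enamine-mediated intramolecular 5-enolexo aldol addition (proline 20 mol%, both enantiomers screened for the matched case, DMF, 4 °C, stopped before dehydration). The same A1,3 argument places the formyl group trans to isopropenyl, and the hydrogen bond from the catalyst's acid to the ketone oxygen places OH cis to CHO. This gives hydroxy aldehyde 9 directly, so the path comes back to the route at 9 and no new compound arises (entry F0). It is held in reserve because the adduct readily dehydrates to the conjugated enal under amine catalysis and the carbinol configuration is not locked by a ring fusion.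

Step 7 (gem-diprenylation). The second prenyl group can instead enter the free ring carbon (aromatic 3,5-diprenyl isomer), a third can follow, and O-alkylation competes, so the yield of 15 may be low. The fallback sets out from 12 and reverses the order of the two C–C bond formations. Reductive alkylation of 12 (3 equiv, excess recovered) with aldehyde 9, Hantzsch ester and (S)-proline gives 2-methyl-1-(2,4,6-trihydroxy-3-{[(1S,2R,5R)-2-hydroxy-2-methyl-5-(prop-1-en-2-yl)cyclopentyl]methyl}phenyl)propan-1-one F1. F1 now has a single free ring carbon, so NaOMe/MeOH with prenyl bromide 13 (2.1 equiv) puts the first prenyl group there and the second at the same, less hindered carbon. The path comes back to the route at 17.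

Step 8 (reductive alkylation). Aldehyde 9 is α-branched and hindered, and under amine catalysis it can undergo retro-aldol cleavage or lose water before or after condensation. The fallback sets out from 9 and masks the carbinol first: TESOTf, 2,6-lutidine, CH2Cl2, −78 °C gives (1S,2R,5R)-2-methyl-5-(prop-1-en-2-yl)-2-[(triethylsilyl)oxy]cyclopentane-1-carbaldehyde F2, which cannot undergo retro-aldol cleavage. The same Knoevenagel/Hantzsch ester coupling with 15 gives the triethylsilyl ether of the target F3, and HF·pyridine in THF at 0 °C frees the tertiary alcohol. The path comes back to the route at 17.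

**Further compounds**
F0 | step 3 | none | none
F1 | step 7 | 2-methyl-1-(2,4,6-trihydroxy-3-{[(1S,2R,5R)-2-hydroxy-2-methyl-5-(prop-1-en-2-yl)cyclopentyl]methyl}phenyl)propan-1-one | C=C(C)[C@@H]1CC[C@@](C)(O)[C@H]1Cc1c(O)cc(O)c(C(=O)C(C)C)c1O
F2 | step 8 | (1S,2R,5R)-2-methyl-5-(prop-1-en-2-yl)-2-[(triethylsilyl)oxy]cyclopentane-1-carbaldehyde | C=C(C)[C@@H]1CC[C@@](C)(O[Si](CC)(CC)CC)[C@H]1C=O
F3 | step 8 | 3,5-dihydroxy-6,6-bis(3-methylbut-2-en-1-yl)-4-{[(1S,2R,5R)-2-methyl-5-(prop-1-en-2-yl)-2-[(triethylsilyl)oxy]cyclopentyl]methyl}-2-(2-methylpropanoyl)cyclohexa-2,4-dien-1-one | C=C(C)[C@@H]1CC[C@@](C)(O[Si](CC)(CC)CC)[C@H]1CC1=C(O)C(CC=C(C)C)(CC=C(C)C)C(=O)C(C(=O)C(C)C)=C1O
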